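**Retrosynthetic overview**

- The aryl ketone is disconnected last: target ⇒ cis-fused γ-lactone + 3,4,5-trimethoxyphenyllithium. The cis pair (hydroxymethyl on C3, aroyl on C4) is carried as a lactone ring, so the epimerizable C4 centre stays locked until the final step.
- Lactone ⇒ all-trans 2-aryl-4-alkenyl-tetrahydrofuran-3-carbaldehyde (reduce CHO, cleave the alkene to CHO, epimerize into the cis lactol, oxidize).
- Tetrahydrofuran ⇒ seven-membered 4,5-dihydro-1,3-dioxepine (cyclic vinyl acetal) by Lewis-acid 1,3 O-to-C ring contraction. The enabling feature is the array ring O–C2(aryl)–C3–CH2OH, a β-alkoxy aldehyde (aldol) unit at a benzylic carbon; in the precursor the future CH2OH carbon and its oxygen are ring members (enol ether O–CH=C) and are the two atoms extruded as the formyl group.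
- Dioxepine ⇒ mirror-symmetric acetal of (Z)-but-2-ene-1,4-diol and 3,4-dimethoxybenzaldehyde + an alkenyl triflate; an asymmetric Heck reaction sets the single controlling stereocentre.
- Ring order: seven-membered acetal ring, then the tetrahydrofuran by contraction, then a temporary lactone ring that is opened at the end; both arenes are bought.

Key step: step 4

Remark on the chemistry (assumption): the sense of induction of the (S)-configured P,N ligand in the Heck step is assigned by analogy with other cyclic alkenes; should the opposite enantiomer predominate, the (R)-ligand is used and nothing else changes. The alkenyl triflate is treated as a compound to be made.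

**Route**

Step 1
Reactants: 1 2-methylpropanal
Product: 2 2-methylprop-1-en-1-yl trifluoromethanesulfonate
Conditions: Tf2O, 2,6-di-tert-butyl-4-methylpyridine, CH2Cl2, 0 °C → reflux
Reagents that add atoms: trifluoromethanesulfonic anhydride, O=S(=O)(OS(=O)(=O)C(F)(F)F)C(F)(F)F
Why: O-triflation of the enolizable aldehyde followed by elimination with the hindered pyridine (enol triflate formation) should give the alkenyl triflate, with no E/Z issue because the β-carbon carries two methyl groups.

Step 2
Reactants: 3 (Z)-but-2-ene-1,4-diol; 4 3,4-dimethoxybenzaldehyde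
Product: 5 2-(3,4-dimethoxyphenyl)-4,7-dihydro-1,3-dioxepine
Conditions: p-TsOH·H2O (cat.), benzene, reflux, azeotropic removal of water
Reagents that add atoms: none
Why: Acid-catalysed acetalization with removal of water should close the seven-membered cis-allylic acetal, which has a mirror plane and therefore no stereocentre to control.

Step 3
Reactants: 5 2-(3,4-dimethoxyphenyl)-4,7-dihydro-1,3-dioxepine (3 equiv); 2 2-methylprop-1-en-1-yl trifluoromethanesulfonate
Product: 6 (5S)-2-(3,4-dimethoxyphenyl)-5-(2-methylprop-1-en-1-yl)-4,5-dihydro-1,3-dioxepine (both C2 epimers)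
Conditions: Pd2(dba)3·CHCl3 (3 mol%, zerovalent palladium source), (S)-4-tert-butyl-2-[2-(diphenylphosphanyl)phenyl]-4,5-dihydro-1,3-oxazole (7 mol%), i-Pr2NEt (2 equiv), THF, 60 °C
Reagents that add atoms: none
Why: Asymmetric intermolecular Heck reaction on the cationic palladium path, a known reaction class for 4,7-dihydro-1,3-dioxepines: syn alkenyl-palladation of one enantiotopic alkene carbon and syn β-hydride elimination toward the ring oxygen (the hydrogen on the new stereocentre is anti to palladium) should give the enol ether, with the C5 stereocentre set by the chiral P,N ligand.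

Step 4
Reactants: 6 (5S)-2-(3,4-dimethoxyphenyl)-5-(2-methylprop-1-en-1-yl)-4,5-dihydro-1,3-dioxepine
Product: 9 (2S,3S,4S)-2-(3,4-dimethoxyphenyl)-4-(2-methylprop-1-en-1-yl)oxolane-3-carbaldehyde (all-trans), via ring-opened oxocarbenium enol silane 7 (not isolated), via 2,3-cis aldehyde 8 (not isolated)
Conditions: TMSOTf (0.2 equiv), CH2Cl2, −78 °C until 6 is consumed, then warm to 0 °C; Et3N, aq. NaHCO3
Reagents that add atoms: none
Why: TMSOTf should ionize the acetal at the enol-ether oxygen to give the ion pair 7 (a Z silyl enol ether tethered to an oxocarbenium ion conjugated to the 3,4-dimethoxyphenyl ring), which recombines through carbon in an intramolecular Mukaiyama aldol-type step and releases the silyl cation, so that the enol oxygen and its carbon leave the ring as the formyl group (net 1,3 O-to-C shift, seven- to five-membered). The closest known reaction type is the Lewis-acid ring contraction of 2-aryl-5-substituted 4,5-dihydro-1,3-dioxepines to tetrahydrofuran-3-carbaldehydes, the seven-to-five relative of the Petasis–Ferrier rearrangement. The tetrahydrofuran is closed by a 5-(enolexo)-endo-trig attack of the enol silane carbon on the oxocarbenium carbon, a mode that is fast for cationic electrophiles of this kind. The C3 stereocentre should form anti to the isobutenyl group on the adjacent pre-set carbon, because the enol silane reacts in the conformer that minimizes allylic 1,3-strain and the tethered oxocarbenium lies on the face opposite that substituent; the C2 stereocentre should form cis to the formyl group under kinetic control (8), but the C2–C3 bond re-ionizes on warming, so the mixture should converge on the all-trans isomer 9, the most stable of the four. The step needs ionization at the enol-ether oxygen and not at the alkyl oxygen (only the former gives a silyl enol ether and an aryl-stabilized cation) and capture by the enol silane and not by the isobutenyl alkene or the arene (the enol silane is by far the strongest π-nucleophile and is held in the ion pair). The isobutenyl-bearing carbon has no acidifying group and cannot epimerize, so the enantiomeric purity from step 3 is relayed to C2 and C3.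

Step 5
Reactants: 9 (2S,3S,4S)-2-(3,4-dimethoxyphenyl)-4-(2-methylprop-1-en-1-yl)oxolane-3-carbaldehyde
Product: 10 [(2S,3R,4S)-2-(3,4-dimethoxyphenyl)-4-(2-methylprop-1-en-1-yl)oxolan-3-yl]methanol
Conditions: NaBH4, MeOH, 0 °C
Reagents that add atoms: none
Why: Chemoselective hydride reduction of the aldehyde should give the primary alcohol without a new stereocentre, and any epimerization at C3 before reduction is harmless because the all-trans isomer is already the thermodynamic one.

Step 6
Reactants: 10 [(2S,3R,4S)-2-(3,4-dimethoxyphenyl)-4-(2-methylprop-1-en-1-yl)oxolan-3-yl]methanol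
Product: 13 (3aR,4S,6aR)-4-(3,4-dimethoxyphenyl)hexahydrofuro[3,4-c]furan-1-ol (anomer mixture), via trans hydroxy aldehyde 11 (not isolated), via cis hydroxy aldehyde 12 (not isolated)
Conditions: O3, CH2Cl2/MeOH 4:1, −78 °C (Sudan Red 7B end-point); PPh3, −78 °C → rt; then DBU (0.2 equiv), CH2Cl2, rt
Reagents that add atoms: ozone, [O-][O+]=O
Why: Ozonolysis with reductive work-up should cleave the trisubstituted alkene far faster than the dimethoxyarene, and DBU should then epimerize the aldehyde α-carbon through its enolate; only the cis isomer 12 can close to the five-membered lactol, which drains the equilibrium and sets this centre under thermodynamic control through the cis ring fusion.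

Step 7
Reactants: 13 (3aR,4S,6aR)-4-(3,4-dimethoxyphenyl)hexahydrofuro[3,4-c]furan-1-ol
Product: 14 (3aR,4S,6aR)-4-(3,4-dimethoxyphenyl)tetrahydro-1H,3H-furo[3,4-c]furan-1-one (aryl on the convex face)
Conditions: TEMPO (10 mol%), PhI(OAc)2 (1.2 equiv), CH2Cl2, rt
Reagents that add atoms: none
Why: Oxoammonium (TEMPO) oxidation of the lactol to the lactone should leave the electron-rich arene and the ether untouched, and the cis ring fusion keeps the α-stereocentre fixed.

Step 8
Reactants: 14 (3aR,4S,6aR)-4-(3,4-dimethoxyphenyl)tetrahydro-1H,3H-furo[3,4-c]furan-1-one; 15 5-bromo-1,2,3-trimethoxybenzene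
Product: 18 (3,4,5-trimethoxyphenyl)[(3R,4R,5S)-5-(3,4-dimethoxyphenyl)-4-(hydroxymethyl)oxolan-3-yl]methanone, via 3,4,5-trimethoxyphenyllithium 16 (not isolated), via lithium lactolate 17 (not isolated)
Conditions: 15, n-BuLi, THF, −78 °C; cannulate into 14, THF, −78 °C; AcOH in THF, −78 °C, then warm
Reagents that add atoms: none
Why: Bromine–lithium exchange and single addition of the aryllithium to the γ-lactone should stop at the lithium lactolate 17, which is stable at −78 °C and releases the ketone only on the cold acetic acid quench, so a second addition is avoided and the 3,4-cis configuration inherited from the ring fusion is kept without base-mediated epimerization.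

**Compound list**

1 | 2-methylpropanal | CC(C)C=O | starting material
2 | 2-methylprop-1-en-1-yl trifluoromethanesulfonate | CC(C)=COS(=O)(=O)C(F)(F)F | intermediate
3 | (Z)-but-2-ene-1,4-diol | OC/C=C\CO | starting material
4 | 3,4-dimethoxybenzaldehyde | COc1ccc(C=O)cc1OC | starting material
5 | 2-(3,4-dimethoxyphenyl)-4,7-dihydro-1,3-dioxepine | COc1ccc(C2OCC=CCO2)cc1OC | intermediate
6 | (5S)-2-(3,4-dimethoxyphenyl)-5-(2-methylprop-1-en-1-yl)-4,5-dihydro-1,3-dioxepine, both epimers at the acetal carbon (that centre is destroyed in step 4) | COc1ccc(C2OC[C@@H](C=C(C)C)C=CO2)cc1OC | intermediate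
7 | ring-opened ion pair: [(3,4-dimethoxyphenyl)methylidene][(2S,3Z)-2-(2-methylprop-1-en-1-yl)-4-(trimethylsilyloxy)but-3-en-1-yl]oxonium triflate | COc1ccc(C=[O+]C[C@@H](C=C(C)C)/C=C\O[Si](C)(C)C)cc1OC.[O-]S(=O)(=O)C(F)(F)F | intermediate
8 | (2R,3S,4S)-2-(3,4-dimethoxyphenyl)-4-(2-methylprop-1-en-1-yl)oxolane-3-carbaldehyde (2,3-cis, 3,4-trans) | COc1ccc([C@@H]2OC[C@@H](C=C(C)C)[C@@H]2C=O)cc1OC | intermediate
9 | (2S,3S,4S)-2-(3,4-dimethoxyphenyl)-4-(2-methylprop-1-en-1-yl)oxolane-3-carbaldehyde (all-trans) | COc1ccc([C@H]2OC[C@@H](C=C(C)C)[C@@H]2C=O)cc1OC | intermediate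
10 | [(2S,3R,4S)-2-(3,4-dimethoxyphenyl)-4-(2-methylprop-1-en-1-yl)oxolan-3-yl]methanol | COc1ccc([C@H]2OC[C@@H](C=C(C)C)[C@@H]2CO)cc1OC | intermediate
11 | (3S,4R,5S)-5-(3,4-dimethoxyphenyl)-4-(hydroxymethyl)oxolane-3-carbaldehyde (formyl trans to hydroxymethyl) | COc1ccc([C@H]2OC[C@@H](C=O)[C@@H]2CO)cc1OC | intermediate
12 | (3R,4R,5S)-5-(3,4-dimethoxyphenyl)-4-(hydroxymethyl)oxolane-3-carbaldehyde (formyl cis to hydroxymethyl) | COc1ccc([C@H]2OC[C@H](C=O)[C@@H]2CO)cc1OC | intermediate
13 | (3aR,4S,6aR)-4-(3,4-dimethoxyphenyl)hexahydrofuro[3,4-c]furan-1-ol, cis-fused lactol, both anomers | COc1ccc([C@H]2OC[C@H](C(O)OC3)[C@@H]23)cc1OC | intermediate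
14 | (3aR,4S,6aR)-4-(3,4-dimethoxyphenyl)tetrahydro-1H,3H-furo[3,4-c]furan-1-one, cis-fused lactone, aryl on the convex face | COc1ccc([C@H]2OC[C@H](C(=O)OC3)[C@@H]23)cc1OC | intermediate
15 | 5-bromo-1,2,3-trimethoxybenzene | COc1cc(Br)cc(OC)c1OC | starting material
16 | 3,4,5-trimethoxyphenyllithium | [Li]c1cc(OC)c(OC)c(OC)c1 | intermediate
17 | lithium (3aR,4S,6aR)-4-(3,4-dimethoxyphenyl)-1-(3,4,5-trimethoxyphenyl)hexahydrofuro[3,4-c]furan-1-olate | COc1ccc([C@H]2OC[C@H](C([O-])(c3cc(OC)c(OC)c(OC)c3)OC4)[C@@H]24)cc1OC.[Li+] | intermediate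
18 | (3,4,5-trimethoxyphenyl)[(3R,4R,5S)-5-(3,4-dimethoxyphenyl)-4-(hydroxymethyl)oxolan-3-yl]methanone | COc1ccc([C@H]2OC[C@H](C(=O)c3cc(OC)c(OC)c(OC)c3)[C@@H]2CO)cc1OC | target

**Step count and risks**

Total step count: 8. Longest linear sequence: 7 steps (steps 2 to 8, from 3 and 4); step 1 is a one-step side branch.

Three steps most likely to fail:

1. Step 3. The risk is poor enantiofacial discrimination, or migration of the new enol-ether double bond by re-addition of the palladium hydride, when an alkenyl triflate is used. The fallback sets out from 5 and comes back at 10. The Heck coupling is run with an achiral catalyst (Pd(OAc)2, PPh3, i-Pr2NEt), which should give 6 together with its enantiomer (5R)-2-(3,4-dimethoxyphenyl)-5-(2-methylprop-1-en-1-yl)-4,5-dihydro-1,3-dioxepine F1. Steps 4 and 5 applied to this mixture should give 9 and 10 together with (2R,3R,4R)-2-(3,4-dimethoxyphenyl)-4-(2-methylprop-1-en-1-yl)oxolane-3-carbaldehyde F2 and [(2R,3S,4R)-2-(3,4-dimethoxyphenyl)-4-(2-methylprop-1-en-1-yl)oxolan-3-yl]methanol F3. The alcohol mixture is esterified with (S)-O-acetylmandelic acid (DCC, DMAP, CH2Cl2) to the diastereomeric esters [(2S,3R,4S)-2-(3,4-dimethoxyphenyl)-4-(2-methylprop-1-en-1-yl)oxolan-3-yl]methyl (2S)-2-acetoxy-2-phenylacetate F4 and [(2R,3S,4R)-2-(3,4-dimethoxyphenyl)-4-(2-methylprop-1-en-1-yl)oxolan-3-yl]methyl (2S)-2-acetoxy-2-phenylacetate F5, which are separated by chromatography or crystallization. Methanolysis of F4 (K2CO3, MeOH) returns 10.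

2. Step 4. The risk is incomplete convergence on the all-trans isomer, or capture of the re-formed oxocarbenium ion by the isobutenyl alkene (Prins-type closure) during the warm equilibration. The fallback sets out from 6 and comes back at 14. The contraction is run under kinetic control only (TMSOTf, CH2Cl2, −78 °C, cold Et3N quench) and 8 is isolated. NaBH4 reduction should give [(2R,3R,4S)-2-(3,4-dimethoxyphenyl)-4-(2-methylprop-1-en-1-yl)oxolan-3-yl]methanol F6. Ozonolysis with PPh3 work-up should give (3S,4R,5R)-5-(3,4-dimethoxyphenyl)-4-(hydroxymethyl)oxolane-3-carbaldehyde F7, which DBU epimerizes to (3R,4R,5R)-5-(3,4-dimethoxyphenyl)-4-(hydroxymethyl)oxolane-3-carbaldehyde F8, and this closes to the lactol (3aR,4R,6aR)-4-(3,4-dimethoxyphenyl)hexahydrofuro[3,4-c]furan-1-ol F9. TEMPO and PhI(OAc)2 should give the endo-aryl lactone (3aR,4R,6aR)-4-(3,4-dimethoxyphenyl)tetrahydro-1H,3H-furo[3,4-c]furan-1-one F10. Its benzylic ether carbon is then equilibrated with acid (BF3·OEt2 cat., CH2Cl2) through reversible ionization of the benzylic C–O bond, which should move the aryl group to the convex face and give 14; this moves the thermodynamic correction of the benzylic centre to a stage where no alkene is present.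

3. Step 8. The risk is premature collapse of the lactolate followed by a second addition of the aryllithium, or enolization of the lactone instead of addition. The fallback sets out from 13 and comes back at 18. The lactol is treated with 3,4,5-trimethoxyphenylmagnesium bromide (from 15 and Mg, 2.5 equiv, THF, 0 °C), which should add once to the open hydroxy aldehyde and give the diol (3,4,5-trimethoxyphenyl)[(3R,4R,5S)-5-(3,4-dimethoxyphenyl)-4-(hydroxymethyl)oxolan-3-yl]methanol F11 as a mixture of carbinol epimers. Chemoselective oxidation of the electron-rich benzylic alcohol with MnO2 (CH2Cl2, rt) should then give 18 without touching the primary alcohol.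

**Further compounds**

F1 | step 3 | (5R)-2-(3,4-dimethoxyphenyl)-5-(2-methylprop-1-en-1-yl)-4,5-dihydro-1,3-dioxepine | COc1ccc(C2OC[C@H](C=C(C)C)C=CO2)cc1OC
F2 | step 3 | (2R,3R,4R)-2-(3,4-dimethoxyphenyl)-4-(2-methylprop-1-en-1-yl)oxolane-3-carbaldehyde | COc1ccc([C@@H]2OC[C@H](C=C(C)C)[C@H]2C=O)cc1OC
F3 | step 3 | [(2R,3S,4R)-2-(3,4-dimethoxyphenyl)-4-(2-methylprop-1-en-1-yl)oxolan-3-yl]methanol | COc1ccc([C@@H]2OC[C@H](C=C(C)C)[C@H]2CO)cc1OC
F4 | step 3 | [(2S,3R,4S)-2-(3,4-dimethoxyphenyl)-4-(2-methylprop-1-en-1-yl)oxolan-3-yl]methyl (2S)-2-acetoxy-2-phenylacetate | COc1ccc([C@H]2OC[C@@H](C=C(C)C)[C@@H]2COC(=O)[C@@H](OC(C)=O)c3ccccc3)cc1OC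
F5 | step 3 | [(2R,3S,4R)-2-(3,4-dimethoxyphenyl)-4-(2-methylprop-1-en-1-yl)oxolan-3-yl]methyl (2S)-2-acetoxy-2-phenylacetate | COc1ccc([C@@H]2OC[C@H](C=C(C)C)[C@H]2COC(=O)[C@@H](OC(C)=O)c3ccccc3)cc1OC
F6 | step 4 | [(2R,3R,4S)-2-(3,4-dimethoxyphenyl)-4-(2-methylprop-1-en-1-yl)oxolan-3-yl]methanol | COc1ccc([C@@H]2OC[C@@H](C=C(C)C)[C@@H]2CO)cc1OC
F7 | step 4 | (3S,4R,5R)-5-(3,4-dimethoxyphenyl)-4-(hydroxymethyl)oxolane-3-carbaldehyde | COc1ccc([C@@H]2OC[C@@H](C=O)[C@@H]2CO)cc1OC
F8 | step 4 | (3R,4R,5R)-5-(3,4-dimethoxyphenyl)-4-(hydroxymethyl)oxolane-3-carbaldehyde | COc1ccc([C@@H]2OC[C@H](C=O)[C@@H]2CO)cc1OC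
F9 | step 4 | (3aR,4R,6aR)-4-(3,4-dimethoxyphenyl)hexahydrofuro[3,4-c]furan-1-ol | COc1ccc([C@@H]2OC[C@H](C(O)OC3)[C@@H]23)cc1OC
F10 | step 4 | (3aR,4R,6aR)-4-(3,4-dimethoxyphenyl)tetrahydro-1H,3H-furo[3,4-c]furan-1-one | COc1ccc([C@@H]2OC[C@H](C(=O)OC3)[C@@H]23)cc1OC
F11 | step 8 | (3,4,5-trimethoxyphenyl)[(3R,4R,5S)-5-(3,4-dimethoxyphenyl)-4-(hydroxymethyl)oxolan-3-yl]methanol | COc1ccc([C@H]2OC[C@H](C(O)c3cc(OC)c(OC)c(OC)c3)[C@@H]2CO)cc1OC
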